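The numbers belong to no real substance; what happens was integrated by code.

Watch the free catalyst, not the catalyst charged.

    catalyst + added ligand ⇌ idle complex, settled at all times (K1 = 67 M⁻¹)
    substrate + partner + catalyst → catalyst + target (k2 = 2.45 × 10⁻⁴ M⁻² s⁻¹)
    partner + protic impurity → quenched reagent (k3 = 1.48 × 10⁻⁴ M⁻¹ s⁻¹)

substrate 1.0 M; partner 2.00 M; protic impurity 0.500 M; catalyst 100 mM; added ligand 64 mM

- apparent order in catalyst when 50% of the substrate are converted (percent change of the rate of making target for one percent more catalyst charged)
- factor on the rate of making target when 50% of the substrate are converted if partner is charged twice over

Step one, held at balance, splits both charges. Its quadratic puts the idle complex, an off-cycle form, at 49.4 mM. That leaves 50.6 mM as c(catalyst), the free catalyst at balance.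

A second way is quicker: let every added ligand bind. Then c(catalyst) is 36.0 mM, and the order is the charge over this amount, 2.78. The two ways part, and the quick one cheats. At its own c(catalyst), the binding constant gives idle complex and free ligand a ratio of only 2.41, so 29.3% of the ligand stays unbound, against its premise.

The balance therefore stands. Differentiating it, with c(substrate) and c(partner) held, the order is the catalyst charge over c(catalyst), divided by one plus the binding constant times the ligand charge over the square of one plus the binding constant times c(catalyst). This gives 1.62.

For partner, my reckoning takes off the full impurity charge, because the impurity's lifetime at the partner charge, 0.938 h, is shorter than the substrate's at that c(catalyst), 11.2 h. At 50% conversion c(partner) is then 1.00 M. A double charge leaves 3.00 M, a rate factor of 3.00.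

The forecast gives 1.62 for the order, on the ground that “added catalyst also soaks up the remaining free ligand”, and 3 for the factor on the rate. Its two values match my reckoning.

The simulation gives 1.6 and 3.00, and both forecast values stand within their margins. At 0.712 h, partner goes to quenched reagent 3.2 times as fast as to target. At 12.0 h that ratio is 0.0039, with 0.500 M of quenched reagent standing. In the flask as charged, the reckoned 50.6 mM is 50.6% of the catalyst charged, and the share of free catalyst stands at 50.6% at 47.1 h. In the flask charged with twice the catalyst, the same balance gives 142 mM free, a factor of 2.81, and the rate there changes by a factor of 2.88.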